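**Plan**

Retrosynthesis: the polyene is cut at C11=C12 (Wittig) into a C15 end-group phosphonium salt and a C25 polyenal. The polyenal is cut at C11'=C12' into the C10 dialdehyde and a C15 salt from pseudoionone, and the end-group salt is cut at C7=C8 (Horner–Wadsworth–Emmons, C5 phosphonate) to a C10 cyclopentanecarbaldehyde.
The cyclopentane C2–C6 carries C7 on C6, a fully substituted C5 (methyl C18, oxygen) and the isopropenyl group (C1, C16, C17) on C2. Re-inserting C7 between C5 and C6 gives a cyclohexanone whose ten carbons (C1–C7, C16–C18) are those of carvone, so the C5–C6 bond is cut by a Wolff ring contraction.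
Forward: (S)-carvone → trans-epoxide → α-ketol → silyl ether → 6-diazo ketone → photochemical ring contraction (the only ring-forming event, six- to five-membered) → C10 aldehyde → C15 dienoate → C15 salt. In parallel pseudoionone → C15 salt → C25 aldehyde, and the two halves are joined last.
Stereochemistry: C2 comes from (S)-carvone. C5 comes from the substrate-controlled epoxidation (oxygen trans to isopropenyl), kept through hydride opening at C4 and through the Wolff shift (retention). C6 comes from thermodynamic equilibration of the ester, and the E double bonds from E-selective olefinations plus thermal Z→E isomerisation.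

Key step: step 6

Remark: carotenoid numbering is used for all intermediates (C1 isopropenyl carbon, ring C2–C6, C7 the carbon that becomes exocyclic, C18 the methyl on C5); 13, 18 and 21 are taken as purchasable, 13 as its E-rich isomer mixture.

**Route**

Step 1
Reactants: 1 (S)-(+)-carvone
Product: 2 (1S,4S,6S)-1-methyl-4-(prop-1-en-2-yl)-7-oxabicyclo[4.1.0]heptan-2-one
Conditions: 30% aq. H2O2, NaOH (cat.), MeOH, 0 °C
Reagents that add atoms: hydrogen peroxide, OO
Why: Weitz–Scheffer nucleophilic epoxidation touches only the electron-poor enone double bond, and axial attack of hydroperoxide at C4 of the half-chair with equatorial isopropenyl places the oxirane oxygen trans to the isopropenyl group, which is the C5–O configuration of the target (C18 methyl cis to isopropenyl).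

Step 2
Reactants: 2 trans-carvone oxide
Product: 3 (1S,4S)-1-methyl-4-(prop-1-en-2-yl)cyclohexane-1,2-diol (both epimers at the secondary carbinol C7)
Conditions: LiBHEt3 (2.5 equiv), THF, 0 °C → rt; aq. NaOH
Reagents that add atoms: none
Why: LiBHEt3 should first reduce the ketone and then open the trisubstituted oxirane by SN2 hydride attack at its secondary carbon C4 (hydride reduction of an epoxide at the less substituted terminus), so the tertiary C5–O bond keeps its configuration, while the mixed configuration at C7 is erased in step 3.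

Step 3
Reactants: 3 diol (C7 epimers)
Product: 4 (2S,5S)-2-hydroxy-2-methyl-5-(prop-1-en-2-yl)cyclohexan-1-one
Conditions: 2-iodoxybenzoic acid (IBX, 1.5 equiv), DMSO, rt
Reagents that add atoms: none
Why: IBX oxidation converts the secondary alcohol of a 1,2-diol into the ketone without glycol cleavage and cannot touch the tertiary alcohol, so both C7 epimers should converge on one α-ketol.

Step 4
Reactants: 4 α-ketol
Product: 5 (2S,5S)-2-methyl-5-(prop-1-en-2-yl)-2-[(triethylsilyl)oxy]cyclohexan-1-one
Conditions: Et3SiOTf, 2,6-lutidine, CH2Cl2, −78 → 0 °C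
Reagents that add atoms: triethylsilyl trifluoromethanesulfonate, CC[Si](CC)(CC)OS(=O)(=O)C(F)(F)F
Why: Silylation with a silyl triflate and a hindered pyridine base is the standard way to cap a tertiary alcohol, and the silyl ether blocks lactonisation onto the ketene, retro-aldol cleavage and O-acylation in the following steps.

Step 5
Reactants: 5 silyloxy ketone
Product: 7 (3R,6S)-2-diazo-6-methyl-3-(prop-1-en-2-yl)-6-[(triethylsilyl)oxy]cyclohexan-1-one, via trifluoroacetyl ketone 6 (not isolated)
Conditions: LiN(SiMe3)2, THF, −78 °C, then CF3CO2CH2CF3; cold 1 M HCl wash; crude 6, 4-acetamidobenzenesulfonyl azide, Et3N, H2O (1 equiv), MeCN, rt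
Reagents that add atoms: 4-acetamidobenzenesulfonyl azide, CC(=O)Nc1ccc(cc1)S(=O)(=O)N=[N+]=[N-]; 2,2,2-trifluoroethyl trifluoroacetate, O=C(OCC(F)(F)F)C(F)(F)F (its acyl group is carried by 6 only)
Why: Deacylative (Regitz-type) diazo transfer through the trifluoroacetyl ketone is regiochemically fixed, because C5 is fully substituted and the lithium enolate, and hence the diazo group, can form only at C6.

Step 6
Reactants: 7 diazo ketone
Product: 10 methyl (1R,2S,5S)-2-methyl-5-(prop-1-en-2-yl)-2-[(triethylsilyl)oxy]cyclopentane-1-carboxylate, via ketene 8 (not isolated), via C6-epimeric ester 9 (not isolated)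
Conditions: hν (medium-pressure Hg lamp, Pyrex, λ > 300 nm), degassed MeOH, 0 °C; then NaOMe (0.3 equiv), rt
Reagents that add atoms: methanol, CO
Why: Excitation of the diazo ketone, which the ring locks s-Z, should expel N2 with concerted 1,2-shift of the C5–C7 bond onto C6 (Wolff rearrangement), and the resulting ketene 8 adds methanol to give the ester enol and then the ester. The closest known reaction type is the photochemical Wolff ring contraction of 2-diazocyclohexanones to cyclopentanecarboxylates. The cyclopentane arises by ring contraction, a 1,2-alkyl shift that makes C5–C6, and not by an end-to-end cyclisation. C5 migrates with retention, so its configuration is the one set in step 1; C2 is untouched; C6 is set under thermodynamic control, the methoxide funnelling epimer 9 into the ester that is trans to both the isopropenyl and the C18 methyl group. The step needs rearrangement to win over O–H insertion and 1,2-hydrogen shift of a free carbene, which the fixed s-Z geometry and direct irradiation in methanol should secure, and the migrating group is unambiguous because C5 is the only carbon on the carbonyl that can shift.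

Step 7
Reactants: 10 ester
Product: 11 [(1S,2S,5S)-2-methyl-5-(prop-1-en-2-yl)-2-[(triethylsilyl)oxy]cyclopentyl]methanol
Conditions: i-Bu2AlH (2.5 equiv), CH2Cl2, −78 → 0 °C; aq. KNaC4H4O6
Reagents that add atoms: none
Why: Full hydride reduction of the ester to the primary alcohol with i-Bu2AlH is more dependable on this hindered ester than a partial reduction stopped at the aldehyde, and the silyl ether and isopropenyl group are inert.

Step 8
Reactants: 11 primary alcohol
Product: 12 (1R,2S,5S)-2-methyl-5-(prop-1-en-2-yl)-2-[(triethylsilyl)oxy]cyclopentane-1-carbaldehyde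
Conditions: Dess–Martin periodinane, NaHCO3, CH2Cl2, 0 °C → rt
Reagents that add atoms: none
Why: Dess–Martin oxidation under bicarbonate buffer is neutral, so the α-centre C6 (already the thermodynamically preferred one) and the β-silyloxy group should not be disturbed.

Step 9
Reactants: 12 aldehyde; 13 triethyl (E)-3-methyl-4-phosphonobut-2-enoate
Product: 14 ethyl (2E,4E)-3-methyl-5-[(1R,2S,5S)-2-methyl-5-(prop-1-en-2-yl)-2-[(triethylsilyl)oxy]cyclopentyl]penta-2,4-dienoate
Conditions: 13, LiN(SiMe3)2, THF, −78 °C; then 12, −78 → 0 °C; aq. NH4Cl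
Reagents that add atoms: none
Why: Horner–Wadsworth–Emmons olefination with the vinylogous phosphonate should form C7=C8 with E geometry and give the 9E dienoate as the main isomer (a minor 9Z isomer would be removed by chromatography), and the weakly basic phosphonate anion limits enolisation of the aldehyde.

Step 10
Reactants: 14 silyl dienoate
Product: 15 ethyl (2E,4E)-5-[(1R,2S,5S)-2-hydroxy-2-methyl-5-(prop-1-en-2-yl)cyclopentyl]-3-methylpenta-2,4-dienoate
Conditions: HF·pyridine, pyridine, THF, 0 °C → rt
Reagents that add atoms: none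
Why: Fluoride-mediated silyl ether cleavage with buffered HF·pyridine is non-basic, which avoids a vinylogous retro-aldol opening of the ring, and the tertiary non-allylic alcohol should not ionise under these conditions.

Step 11
Reactants: 15 hydroxy dienoate
Product: 16 (2E,4E)-5-[(1R,2S,5S)-2-hydroxy-2-methyl-5-(prop-1-en-2-yl)cyclopentyl]-3-methylpenta-2,4-dien-1-ol
Conditions: i-Bu2AlH (3.5 equiv), CH2Cl2, −78 °C; aq. KNaC4H4O6
Reagents that add atoms: none
Why: 1,2-Reduction of a dienoate with i-Bu2AlH gives the allylic alcohol without conjugate reduction or change of double-bond geometry.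

Step 12
Reactants: 16 dienediol
Product: 17 {(2E,4E)-5-[(1R,2S,5S)-2-hydroxy-2-methyl-5-(prop-1-en-2-yl)cyclopentyl]-3-methylpenta-2,4-dien-1-yl}triphenylphosphonium bromide
Conditions: PPh3·HBr (1.05 equiv), MeOH, 0 °C → rt, dark
Reagents that add atoms: triphenylphosphine hydrobromide, [Br-].[PH+](c1ccccc1)(c1ccccc1)c1ccccc1
Why: Phosphonium salt formation from an allylic alcohol with PPh3·HBr runs through the pentadienyl cation, which the phosphine captures at the unhindered terminus C11 with E,E geometry, while the tertiary C5 alcohol is not allylic and should survive the weak acid.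

Step 13
Reactants: 18 pseudoionone
Product: 19 (4E,6E)-3,7,11-trimethyldodeca-1,4,6,10-tetraen-3-ol (racemic at the carbinol)
Conditions: CH2=CHMgBr, THF, −20 → 0 °C; aq. NH4Cl
Reagents that add atoms: vinylmagnesium bromide, C=C[Mg]Br
Why: Grignard 1,2-addition of the vinyl reagent to the dienone carbonyl gives the tertiary bis-allylic alcohol, whose racemic carbinol centre is destroyed in the next step.

Step 14
Reactants: 19 vinyl carbinol
Product: 20 [(2E,4E,6E)-3,7,11-trimethyldodeca-2,4,6,10-tetraen-1-yl]triphenylphosphonium bromide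
Conditions: PPh3·HBr, MeOH, rt; crystallisation
Reagents that add atoms: triphenylphosphine hydrobromide, [Br-].[PH+](c1ccccc1)(c1ccccc1)c1ccccc1
Why: Ionisation of the tertiary allylic alcohol and capture of the delocalised cation by PPh3 at the primary terminus (SN1-type salt formation with allylic transposition) should give the conjugated triene salt, E at the new trisubstituted bond after crystallisation.

Step 15
Reactants: 20 C15 phosphonium bromide; 21 (2E,4E,6E)-2,7-dimethylocta-2,4,6-trienedial
Product: 23 (2E,4E,6E,8E,10E,12E,14E)-2,7,11,15,19-pentamethylicosa-2,4,6,8,10,12,14,18-octaenal, via 8Z-aldehyde 22 (not isolated)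
Conditions: 21 (3 equiv), NaOMe, CH2Cl2/MeOH, 0 °C → rt, dark; crude in n-heptane, 90 °C
Reagents that add atoms: none
Why: Wittig olefination with the dialdehyde in excess favours condensation at only one of the two equivalent formyl groups, and the sterically hindered Z isomer 22 at the new disubstituted bond should isomerise thermally to the all-E aldehyde.

Step 16
Reactants: 17 end-group phosphonium bromide; 23 C25 aldehyde
Product: 25 target (all-E,2S,5S,6R)-1,16-didehydro-2,6-cyclolycopen-5-ol, via 11Z-polyene 24 (not isolated)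
Conditions: NaOMe (1.5 equiv), CH2Cl2/MeOH, 0 °C → rt, dark, Ar; crude in n-heptane, 90 °C; crystallisation
Reagents that add atoms: none
Why: Wittig olefination joins the two halves at C11=C12 under methoxide conditions that tolerate the free tertiary alcohol, and the hindered 11Z isomer 24 should relax thermally to the all-E polyene, which crystallises.

**Compound list**

1 | (S)-(+)-carvone, (5S)-2-methyl-5-(prop-1-en-2-yl)cyclohex-2-en-1-one | C=C(C)[C@H]1CC=C(C)C(=O)C1 | starting material
2 | (1S,4S,6S)-1-methyl-4-(prop-1-en-2-yl)-7-oxabicyclo[4.1.0]heptan-2-one (oxirane trans to isopropenyl) | C=C(C)[C@H]1C[C@@H]2O[C@]2(C)C(=O)C1 | intermediate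
3 | (1S,4S)-1-methyl-4-(prop-1-en-2-yl)cyclohexane-1,2-diol, both epimers at the secondary carbinol (left open in the SMILES) | C=C(C)[C@H]1CC[C@](C)(O)C(O)C1 | intermediate
4 | (2S,5S)-2-hydroxy-2-methyl-5-(prop-1-en-2-yl)cyclohexan-1-one (OH trans, methyl cis to isopropenyl) | C=C(C)[C@H]1CC[C@](C)(O)C(=O)C1 | intermediate
5 | (2S,5S)-2-methyl-5-(prop-1-en-2-yl)-2-[(triethylsilyl)oxy]cyclohexan-1-one | C=C(C)[C@H]1CC[C@](C)(O[Si](CC)(CC)CC)C(=O)C1 | intermediate
6 | (2S,5S)-2-methyl-5-(prop-1-en-2-yl)-6-(trifluoroacetyl)-2-[(triethylsilyl)oxy]cyclohexan-1-one, enolised β-diketone with no fixed centre at C6, formed in the flask | C=C(C)[C@H]1CC[C@](C)(O[Si](CC)(CC)CC)C(=O)C1C(=O)C(F)(F)F | intermediate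
7 | (3R,6S)-2-diazo-6-methyl-3-(prop-1-en-2-yl)-6-[(triethylsilyl)oxy]cyclohexan-1-one | C=C(C)[C@H]1CC[C@](C)(O[Si](CC)(CC)CC)C(=O)C1=[N+]=[N-] | intermediate
8 | ketene [(2S,5R)-2-methyl-5-(prop-1-en-2-yl)-2-[(triethylsilyl)oxy]cyclopentylidene]methanone, formed in the flask | C=C(C)[C@H]1CC[C@](C)(O[Si](CC)(CC)CC)C1=C=O | intermediate
9 | methyl (1S,2S,5S)-2-methyl-5-(prop-1-en-2-yl)-2-[(triethylsilyl)oxy]cyclopentane-1-carboxylate (ester cis to isopropenyl and to the C18 methyl), formed in the flask | C=C(C)[C@H]1CC[C@](C)(O[Si](CC)(CC)CC)[C@H]1C(=O)OC | intermediate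
10 | methyl (1R,2S,5S)-2-methyl-5-(prop-1-en-2-yl)-2-[(triethylsilyl)oxy]cyclopentane-1-carboxylate (ester trans to isopropenyl and to the C18 methyl) | C=C(C)[C@H]1CC[C@](C)(O[Si](CC)(CC)CC)[C@@H]1C(=O)OC | intermediate
11 | [(1S,2S,5S)-2-methyl-5-(prop-1-en-2-yl)-2-[(triethylsilyl)oxy]cyclopentyl]methanol | C=C(C)[C@H]1CC[C@](C)(O[Si](CC)(CC)CC)[C@@H]1CO | intermediate
12 | (1R,2S,5S)-2-methyl-5-(prop-1-en-2-yl)-2-[(triethylsilyl)oxy]cyclopentane-1-carbaldehyde | C=C(C)[C@H]1CC[C@](C)(O[Si](CC)(CC)CC)[C@@H]1C=O | intermediate
13 | triethyl (E)-3-methyl-4-phosphonobut-2-enoate (C5 phosphonate) | CCOC(=O)/C=C(\C)CP(=O)(OCC)OCC | starting material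
14 | ethyl (2E,4E)-3-methyl-5-[(1R,2S,5S)-2-methyl-5-(prop-1-en-2-yl)-2-[(triethylsilyl)oxy]cyclopentyl]penta-2,4-dienoate | C=C(C)[C@H]1CC[C@](C)(O[Si](CC)(CC)CC)[C@@H]1/C=C/C(C)=C/C(=O)OCC | intermediate
15 | ethyl (2E,4E)-5-[(1R,2S,5S)-2-hydroxy-2-methyl-5-(prop-1-en-2-yl)cyclopentyl]-3-methylpenta-2,4-dienoate | C=C(C)[C@H]1CC[C@](C)(O)[C@@H]1/C=C/C(C)=C/C(=O)OCC | intermediate
16 | (2E,4E)-5-[(1R,2S,5S)-2-hydroxy-2-methyl-5-(prop-1-en-2-yl)cyclopentyl]-3-methylpenta-2,4-dien-1-ol | C=C(C)[C@H]1CC[C@](C)(O)[C@@H]1/C=C/C(C)=C/CO | intermediate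
17 | {(2E,4E)-5-[(1R,2S,5S)-2-hydroxy-2-methyl-5-(prop-1-en-2-yl)cyclopentyl]-3-methylpenta-2,4-dien-1-yl}triphenylphosphonium bromide | C=C(C)[C@H]1CC[C@](C)(O)[C@@H]1/C=C/C(C)=C/C[P+](c1ccccc1)(c1ccccc1)c1ccccc1.[Br-] | intermediate
18 | pseudoionone, (3E,5E)-6,10-dimethylundeca-3,5,9-trien-2-one | CC(C)=CCC/C(C)=C/C=C/C(C)=O | starting material
19 | (4E,6E)-3,7,11-trimethyldodeca-1,4,6,10-tetraen-3-ol, racemic | CC(C)=CCC/C(C)=C/C=C/C(C)(O)C=C | intermediate
20 | [(2E,4E,6E)-3,7,11-trimethyldodeca-2,4,6,10-tetraen-1-yl]triphenylphosphonium bromide | CC(C)=CCC/C(C)=C/C=C/C(C)=C/C[P+](c1ccccc1)(c1ccccc1)c1ccccc1.[Br-] | intermediate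
21 | (2E,4E,6E)-2,7-dimethylocta-2,4,6-trienedial (C10 dialdehyde) | O=C/C(C)=C/C=C/C=C(C)/C=O | starting material
22 | (2E,4E,6E,8Z,10E,12E,14E)-2,7,11,15,19-pentamethylicosa-2,4,6,8,10,12,14,18-octaenal, formed in the flask | O=C/C(C)=C/C=C/C=C(C)/C=C\C=C(C)\C=C\C=C(/C)CCC=C(C)C | intermediate
23 | (2E,4E,6E,8E,10E,12E,14E)-2,7,11,15,19-pentamethylicosa-2,4,6,8,10,12,14,18-octaenal (C25 aldehyde, apo-12'-lycopenal) | O=C/C(C)=C/C=C/C=C(C)/C=C/C=C(C)/C=C/C=C(\C)CCC=C(C)C | intermediate
24 | 11Z isomer of the target (Z at C11=C12, all other chain double bonds E), formed in the flask | C=C(C)[C@H]1CC[C@](C)(O)[C@@H]1/C=C/C(C)=C/C=C\C(C)=C\C=C\C=C(C)\C=C\C=C(C)\C=C\C=C(/C)CCC=C(C)C | intermediate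
25 | CNP0222499.1, (1S,2R,3S)-1-methyl-3-(prop-1-en-2-yl)-2-[(all-E)-3,7,12,16,20,24-hexamethylpentacosa-1,3,5,7,9,11,13,15,17,19,23-undecaen-1-yl]cyclopentan-1-ol, carotenoid descriptors 2S,5S,6R | C=C(C)[C@H]1CC[C@](C)(O)[C@@H]1/C=C/C(C)=C/C=C/C(C)=C/C=C/C=C(C)/C=C/C=C(C)/C=C/C=C(\C)CCC=C(C)C | target

**Step count and risks**

Total step count: 16. Longest linear sequence: 13 steps (steps 1–12 and 16, from carvone 1 to 25); steps 13–15 form the convergent branch.

Steps most likely to fail:

Step 2. Hydride could attack the fully substituted oxirane carbon C5 in a trans-diaxial opening, which would give the 1,3-diol and destroy the C5–O bond. The fallback sets out from carvone 1: Mukaiyama-type reductive α-hydroxylation of the enone with Mn(dpm)3 (cat.), PhSiH3 and O2 in i-PrOH at 0 °C, where the electron-poor enone should react ahead of the isopropenyl group, gives the α-hydroperoxy ketone F1, which P(OEt)3 reduces in the same flask. Capture of the planar C5 radical by O2 has no dependable facial bias, so ketol 4 would have to be separated by chromatography from its C5 epimer, the (2R,5S)-ketol F2. The route is rejoined at 4.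

Step 6. The ester enolate could eliminate triethylsilanolate, or the silyl group could be lost with retro-aldol ring opening, during the methoxide equilibration, on top of an unfavourable kinetic ratio at C6 from protonation of the ester enol. The fallback sets out from diazo ketone 7: the same photochemical ring contraction run in THF with MeNHOMe as the ketene trap gives the N-methoxy-N-methyl amide F3 as C6 epimers, which i-Bu2AlH (THF, −78 °C) reduces directly to the aldehyde. An aldehyde α-centre equilibrates under far milder conditions (DBU cat., CH2Cl2, rt), which converts the cis aldehyde F4 into 12, where the route is rejoined without any alkoxide and one step shorter.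

Step 9. Addition of the bulky phosphonate anion to the aldehyde, flanked by the quaternary C5 and by C2, may be slow, so that enolisation with β-elimination of the silanolate or epimerisation at C6 competes. The fallback sets out from aldehyde 12: Takai olefination (CrCl2, CHI3, THF, 0 °C), which is non-basic and tolerates hindered enolisable aldehydes, gives the E-vinyl iodide F5. Stille coupling with ethyl (E)-3-(tributylstannyl)but-2-enoate (Pd(PPh3)4, CuI, DMF, rt), with retention of both double-bond geometries, then gives dienoate 14, where the route is rejoined.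

**Further compounds**

F1 | step 2 | (5S)-2-hydroperoxy-2-methyl-5-(prop-1-en-2-yl)cyclohexan-1-one, both C2 epimers | C=C(C)[C@H]1CCC(C)(OO)C(=O)C1
F2 | step 2 | (2R,5S)-2-hydroxy-2-methyl-5-(prop-1-en-2-yl)cyclohexan-1-one | C=C(C)[C@H]1CC[C@@](C)(O)C(=O)C1
F3 | step 6 | (2S,5S)-N-methoxy-N,2-dimethyl-5-(prop-1-en-2-yl)-2-[(triethylsilyl)oxy]cyclopentane-1-carboxamide, both C1 epimers | C=C(C)[C@H]1CC[C@](C)(O[Si](CC)(CC)CC)C1C(=O)N(C)OC
F4 | step 6 | (1S,2S,5S)-2-methyl-5-(prop-1-en-2-yl)-2-[(triethylsilyl)oxy]cyclopentane-1-carbaldehyde | C=C(C)[C@H]1CC[C@](C)(O[Si](CC)(CC)CC)[C@H]1C=O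
F5 | step 9 | triethyl{[(1S,2S,3S)-2-[(E)-2-iodoethenyl]-1-methyl-3-(prop-1-en-2-yl)cyclopentyl]oxy}silane | C=C(C)[C@H]1CC[C@](C)(O[Si](CC)(CC)CC)[C@@H]1/C=C/I
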